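Readings and results are simulated on assumed constants.

If starting material comes back, the coupling is not one-way: in the teal run it reads 73.2% at 1.00 min and 81.0% at 4.00 min, while target falls to 15.2%.

| flask | starting material | coupling partner | protic impurity | remark | time |
|---|---|---|---|---|---|
| teal | 0.045 M | 1.2 equiv | 1.8 mM | run made earlier |  |
| grey | 0.18 M | 1.2 equiv | 1.8 mM | run made earlier |  |
| flask | 0.090 M | 1.20 equiv | 1.80 mM |  | 6.0 min |

- teal (time / min: target / %, starting material / %): 0.200: 9.8, 86.5; 0.333: 13.5, 81.6; 0.667: 21.2, 76.4; 1.00: 22.0, 73.2; 2.00: 21.7, 74.4; 4.00: 15.2, 81.0
- grey (time / min: target / %, starting material / %): 0.200: 28.9, 70.8; 0.333: 32.0, 65.9; 0.667: 31.8, 66.5; 1.00: 28.6, 70.1; 2.00: 21.2, 78.2; 4.00: 12.5, 86.8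

(scatter of a reading: 0.5 percentage points)

* when, up to 6.0 min, the flask holds most target
* the amount of target, in percent of the starting material charged, at that time



The main step is therefore taken as a reversible coupling. Next comes the protic impurity. At 4.00 min the teal readings sum 3.8 percentage points short, and the grey readings 0.7 points, close to the impurity's share of each charge, 4.00% and 1.00%. In the flask that share is 2.00%, a small cut. Last comes a loss of coupling partner, inferred from target falling as starting material returns.

With these three processes, the height of the hump is what remains to be estimated. The highest target reading is 22.0% in teal and 32.0% in grey. That is 5 points for each doubling of the starting concentration, with equivalents and impurity held: call this rise the gain per doubling, g. My own reckoning from teal puts the flask at 27.0%.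

The forecast gives 27.5% at 0.8 min, 0.5 points above my own reckoning, and its grounds are the same kind of step: “so I interpolate on a log scale”.

The flask gives 28.7% at 0.748 min, so the forecast holds within its margins.

    starting material + coupling partner ⇌ target + by-product (K = 0.350, k = 0.200 L mol⁻¹ s⁻¹)
    starting material + protic impurity → quenched substrate (k = 5.00 L mol⁻¹ s⁻¹)
    coupling partner → decomposed reagent (k = 0.0200 s⁻¹)

At 0.676 min the flask's coupling partner passes into decomposed reagent 1.6 times as fast as into target by the forward step alone, and 28.3% of its charge stands at the best time. The flask lies 1.7 points above the reckoning with g, and the climb from the teal reading to the flask exceeds that from the flask to the grey reading. For the neighbour flask at 0.054 M, g gives 23.3%; the computed peak is 24.4%.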